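(The earlier runs and the new flask are simulated on assumed constants; noise was put on by code.)

Read the green run as the fraction of starting material left, not the fraction of target made, the kineticist urged when the meeting on this flask opened.

- green: starting material 34 mM; reagent 3 equiv (fed, over 20 min); free catalyst 0.1 mol%; added ligand 57 µM; the very flask that is asked about, followed so far; the fed solution adds 0.20 times the starting volume
- flask: starting material 34 mM; reagent 3.00 equiv (fed, over 20 min); free catalyst 0.1 mol%; added ligand 57 µM; time 4.0 h; the fed solution adds 0.20 times the starting volume

- green (time / min: target / %, starting material / %): 5.00: 0, 98; 15.0: 9, 93; 30.0: 20, 79; 40.0: 29, 70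

(scatter of a reading: 2 percentage points)

- charges are per starting volume, the dose included; the dosed solution carries all of it
- on the list of suspects stand: starting material + free catalyst -> catalyst intermediate A; catalyst intermediate A -> catalyst intermediate B; reagent + catalyst intermediate B -> catalyst intermediate C; catalyst intermediate C -> catalyst intermediate D; catalyst intermediate D -> free catalyst + target; free catalyst + added ligand <-> idle complex

- the best time, 4.0 h at the latest, for target
- the amount of target, in percent of the starting material charged, at that time

The kineticist pointed out that the green run is this very flask, followed so far. She took the reading of 93% starting material at 15.0 min, past the induction though still inside the feed, and that of 70% at 40.0 min. The slope between them, 0.0114 min⁻¹, she called the loss constant: the fall of the logarithm of the fraction left per minute, a pseudo-first-order constant, read with a scatter of 2 percentage points on each reading.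

The process chemist objected that [added ligand] at 57 µM stands higher than the catalyst charge of 34.0 µM, so the constant might drift as the idle complex forms. She accepted it as a working number, since starting material and target still sum to 99.0% at the last reading and no step on the list of suspects consumes target.

Carried from 40.0 min to 4.0 h, our reckoning leaves 7.21% of the starting material, so we committed to the end of the window and 92.8% of target.

The forecast gave 96% at 4 h, a figure higher than ours, on the ground that “No listed step destroys target”.

The flask gives 95.5% at 4.00 h, with 4.45% of starting material left against our 7.21%.

    starting material + free catalyst → catalyst intermediate A (k = 1300 M⁻¹ min⁻¹)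
    catalyst intermediate A → catalyst intermediate B (k = 1600 min⁻¹)
    reagent + catalyst intermediate B → catalyst intermediate C (k = 480 M⁻¹ min⁻¹)
    catalyst intermediate C → catalyst intermediate D (k = 110 min⁻¹)
    catalyst intermediate D → free catalyst + target (k = 56.0 min⁻¹)
    free catalyst + added ligand ⇌ idle complex, settled at all times (K = 32000 M⁻¹)

Averaged over its whole course this flask has a loss constant of 0.0130 min⁻¹, higher than the green reading of 0.0114 min⁻¹, and its free catalyst rises from 25.4% of the catalyst at 0.333 h to 45.9% at 4.00 h. The neighbouring flask differs in [added ligand] = 0.097 mM, all else held. Its 11.0% of starting material left at 4.00 h gives a loss constant of 0.00919 min⁻¹, lower than this flask's by a ratio of 0.707. In that neighbouring flask, free catalyst ends at 30.5% of the catalyst and target at 89.0%.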